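**Strategy.** Each ring of the symmetric dibenzyl ether is cut at C3–C4 and C6–C1, so that C1(C7)–C2–C3 is a β-ethoxy enone arm on the preformed C7–O–C7' bridge and C4(O)–C5(O)–C6 comes from a 4-methoxyacetoacetate bis(silyl enol ether). One TiCl4-mediated twofold [3+3] cyclocondensation of the bis(enone) ether with two diene units closes both benzene rings and delivers a bis(3-methoxysalicylate). The feature exploited is the vicinal O4/O5 pair flanked by C6 in rings A and B: the C6 ester is a placeholder for bromine. Demethylation, saponification and one sixfold bromination, with ipso-bromodecarboxylation at C6, complete the route.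

Key step: step 4

Remark on numbering: rings A and B are equivalent; in each, C1 carries the benzylic carbon C7, C2, C3 and C6 carry bromine, and C4 and C5 carry hydroxyl.

Assumption: silyl enol ether 5 and diene 6 are drawn with Z double bonds for definiteness; mixtures of geometrical isomers should serve equally, because all of these carbons become aromatic.

**Step 1**
Reactants: 1 diglycolyl chloride (2,2'-oxydiacetyl dichloride); 2 ethyl vinyl ether
Product: 3 1,1'-oxybis[(3E)-4-ethoxybut-3-en-2-one]
Conditions: 2 (6 equiv), pyridine (2.4 equiv), CH2Cl2, 0 °C to rt; cold aq NaHCO3 work-up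
Reagents that add atoms: none
Why: β-C-acylation of an enol ether by an acyl chloride (the acylpyridinium adds to the electron-rich CH2 terminus, then HCl is lost to pyridine) should give the conjugated vinylogous ester in its thermodynamic E form; the α-alkoxy group raises the electrophilicity of the acyl chloride, and pyridine, unlike a trialkylamine, keeps ketene formation low.

**Step 2**
Reactants: 4 methyl 4-methoxyacetoacetate
Product: 5 methyl (2Z)-4-methoxy-3-(trimethylsilyloxy)but-2-enoate
Conditions: Me3SiCl (1.5 equiv), Et3N (1.6 equiv), toluene, 20 °C; filtration and distillation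
Reagents that add atoms: chlorotrimethylsilane, C[Si](C)(C)Cl
Why: O-silylation of the β-keto ester enol (silyl enol ether formation) should give the conjugated 3-silyloxy enoate, the standard first stage on the way to a 1,3-bis(silyloxy)diene.

**Step 3**
Reactants: 5 methyl (2Z)-4-methoxy-3-(trimethylsilyloxy)but-2-enoate
Product: 6 (1Z,3Z)-1,4-dimethoxy-1,3-bis(trimethylsilyloxy)buta-1,3-diene
Conditions: LiN(iPr)2 (commercial LDA, 1.5 equiv), THF, −78 °C; Me3SiCl (1.5 equiv), −78 °C to 20 °C; pentane, filtration under argon, used crude
Reagents that add atoms: chlorotrimethylsilane, C[Si](C)(C)Cl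
Why: kinetic γ-deprotonation of the vinylogous ester at the methoxy-bearing CH2 and O-silylation of the dienolate (silyl ketene acetal formation) should give the electron-rich diene, which is moisture-sensitive and is therefore not purified.

**Step 4**
Reactants: 3 1,1'-oxybis[(3E)-4-ethoxybut-3-en-2-one]; 6 (1Z,3Z)-1,4-dimethoxy-1,3-bis(trimethylsilyloxy)buta-1,3-diene
Product: 8 dimethyl 6,6'-[oxybis(methylene)]bis(2-hydroxy-3-methoxybenzoate), via open-chain bis(conjugate adduct) 7 (not isolated)
Conditions: 6 (3 equiv), TiCl4 (2.2 equiv), 4 Å molecular sieves, CH2Cl2, −78 °C to 20 °C; cold dilute HCl work-up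
Reagents that add atoms: none
Why: TiCl4 activates each vinylogous ester arm of 3, the methoxy-bearing terminus of 6 adds to the enone β-carbon (C3–C4) to give adduct 7, held in the flask as its silyl and titanium enolates, and the remaining silyl enol ether carbon then attacks the ketone in an intramolecular Mukaiyama aldol (C6–C1). Loss of ethanol and water with enolisation aromatises each ring, so that the ester sits on C6 next to the C5 hydroxyl and the methoxy group on C4. The closest known reaction type is the Lewis-acid benzannulation of 1,3-bis(silyl enol ethers) of β-keto esters with β-alkoxy enones, established for salicylates and also for γ-alkoxy dienes, which lead to 3-alkoxysalicylates. Each of the two benzene rings closes by a 6-(enolexo)-exo-trig aldol addition followed by elimination; no stereocentre is set, and the four transient centres of 7 are erased on aromatisation. The step needs site selectivity (diene terminus to the β-carbon, ester-bearing carbon to the ketone), which should follow from the higher nucleophilicity of the diene terminus and the TiCl4-activated β-position of the alkoxy enone. It also needs both arms to react, which the excess of 6 and TiCl4 and the electronic independence of the two arms across the CH2–O–CH2 bridge should secure.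

**Step 5**
Reactants: 8 dimethyl 6,6'-[oxybis(methylene)]bis(2-hydroxy-3-methoxybenzoate)
Product: 9 dimethyl 6,6'-[oxybis(methylene)]bis(2,3-dihydroxybenzoate)
Conditions: AlCl3 (5 equiv), pyridine (20 equiv), CH2Cl2, reflux; cold 1 M HCl work-up
Reagents that add atoms: none
Why: chelation-assisted dealkylation of a 2-methoxyphenol, in which the aluminium phenoxide at O5 binds the neighbouring C4 methoxy oxygen and pyridine removes the methyl group by SN2; the methyl esters and the bridge ether, which cannot form such a chelate with the pyridine-moderated Lewis acid, should stay intact.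

**Step 6**
Reactants: 9 dimethyl 6,6'-[oxybis(methylene)]bis(2,3-dihydroxybenzoate)
Product: 10 6,6'-[oxybis(methylene)]bis(2,3-dihydroxybenzoic acid)
Conditions: LiOH (10 equiv), degassed THF–H2O, 50 °C, argon; then 1 M HCl to pH 3 at 0 °C, EtOAc extraction, used directly
Reagents that add atoms: lithium hydroxide, [Li+].[OH-]
Why: ester saponification (BAc2) under oxygen-free conditions protects the catecholates; at this temperature the bridge alkoxide is too poor a leaving group for quinone-methide formation, and cold, brief acidification should avoid lactonisation of the 2-(alkoxymethyl)benzoic acid.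

**Step 7**
Reactants: 10 6,6'-[oxybis(methylene)]bis(2,3-dihydroxybenzoic acid)
Product: 11 bis(2,3,6-tribromo-4,5-dihydroxybenzyl) ether
Conditions: Br2 (6.1 equiv), NaOAc (8 equiv), MeCN–AcOH, 0 °C to rt, dark; aq Na2S2O4 quench; alcohol-free work-up
Reagents that add atoms: bromine, BrBr
Why: electrophilic aromatic bromination of the catechol at C2 (para to O5) and C3 (ortho to O4), together with ipso attack at C6 (ortho to O5) and loss of CO2, the classical bromodecarboxylation of a salicylic acid; acetate buffering removes HBr before it can cleave the p-hydroxybenzylic ether, the near-stoichiometric charge of Br2 limits ipso attack at C1, and the reductive quench returns any o-quinone to the catechol.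

**Compound list**
1 | diglycolyl chloride (2,2'-oxydiacetyl dichloride) | O=C(Cl)COCC(Cl)=O | starting material
2 | ethyl vinyl ether | C=COCC | starting material
3 | 1,1'-oxybis[(3E)-4-ethoxybut-3-en-2-one] | CCO/C=C/C(=O)COCC(=O)/C=C/OCC | intermediate
4 | methyl 4-methoxyacetoacetate (methyl 4-methoxy-3-oxobutanoate) | COCC(=O)CC(=O)OC | starting material
5 | methyl (2Z)-4-methoxy-3-(trimethylsilyloxy)but-2-enoate | COC/C(O[Si](C)(C)C)=C/C(=O)OC | intermediate
6 | (1Z,3Z)-1,4-dimethoxy-1,3-bis(trimethylsilyloxy)buta-1,3-diene | CO/C=C(O[Si](C)(C)C)/C=C(/OC)O[Si](C)(C)C | intermediate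
7 | dimethyl 8,8'-oxybis(5-ethoxy-4-methoxy-3,7-dioxooctanoate), mixture of diastereomers (four uncontrolled centres, all erased in the same step) | COC(=O)CC(=O)C(OC)C(OCC)CC(=O)COCC(=O)CC(OCC)C(OC)C(=O)CC(=O)OC | intermediate (not isolated)
8 | dimethyl 6,6'-[oxybis(methylene)]bis(2-hydroxy-3-methoxybenzoate) | COC(=O)c1c(O)c(OC)ccc1COCc1ccc(OC)c(O)c1C(=O)OC | intermediate
9 | dimethyl 6,6'-[oxybis(methylene)]bis(2,3-dihydroxybenzoate) | COC(=O)c1c(O)c(O)ccc1COCc1ccc(O)c(O)c1C(=O)OC | intermediate
10 | 6,6'-[oxybis(methylene)]bis(2,3-dihydroxybenzoic acid) | OC(=O)c1c(O)c(O)ccc1COCc1ccc(O)c(O)c1C(=O)O | intermediate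
11 | bis(2,3,6-tribromo-4,5-dihydroxybenzyl) ether | Oc1c(O)c(Br)c(COCc2c(Br)c(O)c(O)c(Br)c2Br)c(Br)c1Br | target

**Step count.** Total: 7 steps. Longest linear sequence: 6 steps (4 → 5 → 6 → 8 → 9 → 10 → 11; step 1 is the second branch).

**Steps most likely to fail**

Step 4. Three processes may intervene:
- only one arm may annulate while the second enone arm is hydrolysed or oligomerised by the Lewis acid;
- the diene terminus may attack the TiCl4-chelated α-alkoxy ketone instead of the β-carbon, which would transpose the benzylic carbon to the position next to the methoxy group;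
- the newly formed p-methoxybenzylic ether may ionise under TiCl4 and close onto the ortho ester.

The fallback separates C–C bond formation from ring closure and keeps strong Lewis acid away from the finished benzylic ether. It sets out from 3 and returns at 8.
- Conjugate addition of ethanol to 3 (EtOH, catalytic NaOEt, 0 °C) should give the bis(β-keto acetal) 1,1'-oxybis(4,4-diethoxybutan-2-one) F1.
- A Mukaiyama-type acetal substitution with diene 6 (catalytic Me3SiOTf, CH2Cl2, −78 °C), in which only the acetal carbon is ionised and the ketones are left alone, should fix the C3–C4 bond without ambiguity and give 7, now isolated after mild aqueous work-up.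
- An intramolecular Knoevenagel-type aldol condensation of 7 (piperidinium acetate, toluene, 60 °C, finished with catalytic TsOH if needed) should close C6–C1 and, with loss of water and ethanol, give 8.

Step 7. Three processes may intervene:
- the catechol may be over-oxidised to the o-quinone;
- bromine may attack ipso at C1, para to the free C4 hydroxyl, with loss of the benzylic arm;
- the p-hydroxybenzylic ether may solvolyse through a quinone methide.

The fallback moves the bromination ahead of the demethylation, so that O4 stays capped as its methyl ether while the electrophile is present. It sets out from 8 and returns at 11.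
- Saponification of 8 (LiOH, THF–H2O, 60 °C) should give 6,6'-[oxybis(methylene)]bis(2-hydroxy-3-methoxybenzoic acid) F2.
- Buffered bromination (Br2, NaOAc, AcOH, rt, gentle warming for the last bromine at C3, which is only ortho to the methoxy group) should give 3,3'-[oxybis(methylene)]bis(2,4,5-tribromo-6-methoxyphenol) F3, by bromodecarboxylation at C6 and substitution at C2 and C3.
- Chelation-assisted demethylation of F3 (AlCl3, pyridine, CH2Cl2, 35 °C, cold dilute HCl work-up) should give 11.

Step 1. Three processes may intervene:
- the α-alkoxy acyl chloride may be dehydrochlorinated to a ketene that adds [2+2] to the vinyl ether;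
- the vinyl ether may polymerise under the HCl set free;
- acylation may stop after the first arm.

The fallback builds the enone from an ynone instead. It sets out from 1 and returns at 3.
- Amidation of 1 (MeNHOMe·HCl, Et3N, CH2Cl2, 0 °C) should give 2,2'-oxybis(N-methoxy-N-methylacetamide) F4.
- Addition of ethynylmagnesium bromide (THF, −78 °C to 0 °C, inverse quench into cold aq NaHSO4 so that the liberated amine does not add to the product) should give 1,1'-oxybis(but-3-yn-2-one) F5.
- Amine-catalysed conjugate addition of ethanol (EtOH, catalytic DABCO, CH2Cl2, 0 °C) should give the E,E-bis(ethoxyenone) 3.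

**Further compounds**
F1 | step 4 | 1,1'-oxybis(4,4-diethoxybutan-2-one) | CCOC(OCC)CC(=O)COCC(=O)CC(OCC)OCC
F2 | step 7 | 6,6'-[oxybis(methylene)]bis(2-hydroxy-3-methoxybenzoic acid) | OC(=O)c1c(O)c(OC)ccc1COCc1ccc(OC)c(O)c1C(=O)O
F3 | step 7 | 3,3'-[oxybis(methylene)]bis(2,4,5-tribromo-6-methoxyphenol) | COc1c(O)c(Br)c(COCc2c(Br)c(O)c(OC)c(Br)c2Br)c(Br)c1Br
F4 | step 1 | 2,2'-oxybis(N-methoxy-N-methylacetamide) | CON(C)C(=O)COCC(=O)N(C)OC
F5 | step 1 | 1,1'-oxybis(but-3-yn-2-one) | C#CC(=O)COCC(=O)C#C
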